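**Plan**
Retrosynthesis: cut the vanillate C–O bond; trace the CH2O-bearing trisubstituted ring alkene to a cyclic β-keto ester; open the CH2–CH2 bond of the cyclopentene to a vinylcyclopropane; remove the cyclopropane CH2 and the isopropyl group from a tetrasubstituted enal; remove one ring carbon with its ester to reach Hagemann's ester.
Forward: six- to seven-membered ring by diazo ester insertion (step 1), cyclopropane fused across the tetrasubstituted alkene (step 5), five-membered ring by 1,3-shift of the cyclopropane CH2 (step 8), then the side chain and the ester.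
Enabling feature: the CH2–CH2 bond of the five-membered ring is allylic to the tetrasubstituted ring-fusion alkene and flanked by the quaternary methyl carbon, so the cyclopentene is the rearrangement product of a cyclopropane (quaternary C, ring-fusion C, CH2) carrying a 3-methylbut-1-en-2-yl group on the ring-fusion carbon.
Stereochemistry: a (−)-MIB-catalysed iPr2Zn addition sets a carbinol centre whose zinc alkoxide directs the Simmons–Smith methylene to one alkene face and so fixes the quaternary carbon; the carbinol is then oxidised away and no later step touches the quaternary centre.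

Key step: step 8

Remark on the chemistry: the ester-bearing ring carbon of 3–12 is carried as an epimeric (in 3 and 12 partly enolised) mixture and is left undefined in the SMILES; it becomes sp2 in step 10.

Step 1
Reactants: 1 ethyl 2-methyl-4-oxocyclohex-2-ene-1-carboxylate (Hagemann's ester, racemic); 2 tert-butyl diazoacetate
Product: 3 5-tert-butyl 1-ethyl 2-methyl-4-oxocyclohept-2-ene-1,5-dicarboxylate
Conditions: BF3·OEt2, CH2Cl2, −20 → 0 °C
Reagents that add atoms: none
Why: Lewis-acid-promoted diazo ester insertion into a cyclic ketone (Tiffeneau–Demjanov-type one-carbon ring expansion), in which the saturated α′-methylene should migrate rather than the vinylic carbon that stays conjugated with the activated carbonyl, so the 3-methyl enone is kept and the diazo carbon arrives next to the ketone carrying the future CH2O carbon as its ester.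

Step 2
Reactants: 3 5-tert-butyl 1-ethyl 2-methyl-4-oxocyclohept-2-ene-1,5-dicarboxylate
Product: 4 5-tert-butyl 1-ethyl 4,4-(ethylenedioxy)-2-methylcyclohept-1-ene-1,5-dicarboxylate
Conditions: HOCH2CH2OH, PPTS (cat.), benzene, reflux (Dean–Stark)
Reagents that add atoms: ethylene glycol (OCCO)
Why: acid-catalysed deconjugative ketalisation, as known for Hagemann's ester itself, should protect the ketone and move the double bond into conjugation with the ethyl ester to give the tetrasubstituted enoate, while PPTS spares the tert-butyl ester.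

Step 3
Reactants: 4 5-tert-butyl 1-ethyl 4,4-(ethylenedioxy)-2-methylcyclohept-1-ene-1,5-dicarboxylate
Product: 5 tert-butyl 2,2-(ethylenedioxy)-5-(hydroxymethyl)-4-methylcyclohept-4-ene-1-carboxylate
Conditions: iBu2AlH (2.2 equiv), CH2Cl2, −78 → −40 °C; aq. potassium sodium tartrate
Reagents that add atoms: none
Why: chemoselective 1,2-hydride reduction of the conjugated ethyl ester to the allylic alcohol, the tert-butyl ester being shielded by its own bulk and by the neighbouring spiro ketal carbon at low temperature.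

Step 4
Reactants: 5 tert-butyl 2,2-(ethylenedioxy)-5-(hydroxymethyl)-4-methylcyclohept-4-ene-1-carboxylate
Product: 6 tert-butyl 2,2-(ethylenedioxy)-5-formyl-4-methylcyclohept-4-ene-1-carboxylate
Conditions: MnO2 (activated, excess), CH2Cl2, rt
Reagents that add atoms: none
Why: allylic alcohol oxidation with MnO2 should give the enal without touching the ketal or the saturated ester.

Step 5
Reactants: 6 tert-butyl 2,2-(ethylenedioxy)-5-formyl-4-methylcyclohept-4-ene-1-carboxylate
Product: 8 tert-butyl (1R,7S)-3,3-(ethylenedioxy)-7-[(1S)-1-hydroxy-2-methylpropyl]-1-methylbicyclo[5.1.0]octane-4-carboxylate, via isopropylzinc alkoxide 7 (not isolated)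
Conditions: iPr2Zn (2 equiv), (2S)-(−)-3-exo-morpholinoisoborneol [(−)-MIB] (5 mol %), toluene/hexane, 0 °C; then Et2Zn, CF3CH2OH, CH2I2 (premixed in CH2Cl2), 0 °C → rt; aq. NH4Cl
Reagents that add atoms: diisopropylzinc (CC(C)[Zn]C(C)C); diiodomethane (ICI)
Why: amino-alcohol-catalysed enantioselective alkylzinc addition followed in the same flask by alkoxide-directed Simmons–Smith cyclopropanation, in which (−)-MIB should deliver isopropyl to the Si face to give the (S)-alkoxide and A1,3 strain holds the carbinol hydrogen in the alkene plane beside the ring methyl, so the zinc alkoxide delivers CH2 to its own face and sets both cyclopropane carbons (1R,7S).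

Step 6
Reactants: 8 tert-butyl (1R,7S)-3,3-(ethylenedioxy)-7-[(1S)-1-hydroxy-2-methylpropyl]-1-methylbicyclo[5.1.0]octane-4-carboxylate
Product: 9 tert-butyl (1R,7S)-3,3-(ethylenedioxy)-1-methyl-7-(2-methylpropanoyl)bicyclo[5.1.0]octane-4-carboxylate
Conditions: Dess–Martin periodinane, NaHCO3, CH2Cl2, rt
Reagents that add atoms: none
Why: Dess–Martin oxidation of the secondary cyclopropyl carbinol removes the relay stereocentre after it has done its work, under buffered conditions that keep the ketal and the cyclopropane intact.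

Step 7
Reactants: 9 tert-butyl (1R,7S)-3,3-(ethylenedioxy)-1-methyl-7-(2-methylpropanoyl)bicyclo[5.1.0]octane-4-carboxylate
Product: 10 tert-butyl (1R,7S)-3,3-(ethylenedioxy)-1-methyl-7-(3-methylbut-1-en-2-yl)bicyclo[5.1.0]octane-4-carboxylate
Conditions: Zn, CH2Br2, TiCl4 (reagent preformed in THF), CH2Cl2, 0 °C → rt
Reagents that add atoms: dibromomethane (BrCBr)
Why: Takai–Lombardo methylenation with the Zn/CH2Br2/TiCl4 gem-dimetallic reagent should convert the doubly α-branched ketone into the 1,1-disubstituted alkene under non-basic conditions that neither enolise the ester next to the ketal nor attack the tert-butyl ester.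

Step 8
Reactants: 10 tert-butyl (1R,7S)-3,3-(ethylenedioxy)-1-methyl-7-(3-methylbut-1-en-2-yl)bicyclo[5.1.0]octane-4-carboxylate
Product: 11 tert-butyl (8aR)-7,7-(ethylenedioxy)-8a-methyl-3-(propan-2-yl)-1,2,4,5,6,7,8,8a-octahydroazulene-6-carboxylate
Conditions: Ni(cod)2 (10 mol %), 1,3-bis(2,6-diisopropylphenyl)imidazol-2-ylidene (10 mol %), toluene, 60 °C
Reagents that add atoms: none
Why: Zerovalent nickel bound to the carbene ligand coordinates the 1,1-disubstituted alkene, inserts oxidatively into the adjacent cyclopropane C–CH2 bond to give a σ-alkyl/η3-allyl nickelacycle, and reductive elimination joins the CH2 to the former vinyl terminus. The closest known reaction type is the nickel–carbene-catalysed vinylcyclopropane-to-cyclopentene rearrangement of unactivated 1,1-disubstituted vinylcyclopropanes. The five-membered ring is closed by a formal 1,3-shift of the cyclopropane CH2 (three- to five-membered ring expansion by reductive elimination from a six-membered metallacycle), which turns the bicyclo[5.1.0] skeleton into the bicyclo[5.3.0] skeleton and leaves the alkene tetrasubstituted at the ring fusion. No new stereocentre is formed, because the quaternary methyl carbon keeps all four bonds and so carries over the configuration set in step 5, while the other cyclopropane carbon becomes sp2. The step needs cleavage of the bond from the alkenyl-bearing carbon to CH2 and not to the quaternary carbon; this is secured by the lower hindrance at CH2, by the bridgehead alkene that the other mode would have to form, and by the absence of β-hydrogen on the neopentyl Ni–CH2, which closes the diene channel. The temperature is well below that at which the thermal homo-1,5-hydrogen shift of the cis methyl/alkenyl pair would compete.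

Step 9
Reactants: 11 tert-butyl (8aR)-7,7-(ethylenedioxy)-8a-methyl-3-(propan-2-yl)-1,2,4,5,6,7,8,8a-octahydroazulene-6-carboxylate
Product: 12 tert-butyl (8aR)-8a-methyl-7-oxo-3-(propan-2-yl)-1,2,4,5,6,7,8,8a-octahydroazulene-6-carboxylate
Conditions: PPTS, acetone/H2O, 55 °C
Reagents that add atoms: water (O)
Why: mild acid-catalysed ketal hydrolysis should free the ketone as the β-keto ester without cleaving the tert-butyl ester or isomerising the tetrasubstituted alkene.

Step 10
Reactants: 12 tert-butyl (8aR)-8a-methyl-7-oxo-3-(propan-2-yl)-1,2,4,5,6,7,8,8a-octahydroazulene-6-carboxylate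
Product: 13 tert-butyl (8aR)-8a-methyl-3-(propan-2-yl)-7-(trifluoromethanesulfonyloxy)-1,2,4,5,8,8a-hexahydroazulene-6-carboxylate
Conditions: Tf2O, iPr2NEt, CH2Cl2, −78 °C
Reagents that add atoms: trifluoromethanesulfonic anhydride (O=S(=O)(OS(=O)(=O)C(F)(F)F)C(F)(F)F)
Why: O-sulfonylation of the β-keto ester enolate gives the enol triflate regiospecifically between the ketone carbon and the ester-bearing carbon, which fixes the ring alkene at the required position.

Step 11
Reactants: 13 tert-butyl (8aR)-8a-methyl-3-(propan-2-yl)-7-(trifluoromethanesulfonyloxy)-1,2,4,5,8,8a-hexahydroazulene-6-carboxylate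
Product: 14 tert-butyl (8aR)-8a-methyl-3-(propan-2-yl)-1,2,4,5,8,8a-hexahydroazulene-6-carboxylate
Conditions: Pd(OAc)2 (5 mol %), PPh3, HCO2H, Bu3N, DMF, 60 °C
Reagents that add atoms: none
Why: palladium-catalysed formate reduction of an enol triflate (oxidative addition, formate-to-hydride exchange, reductive elimination) should replace OTf by H and leave the trisubstituted enoate, the tetrasubstituted alkene being inert.

Step 12
Reactants: 14 tert-butyl (8aR)-8a-methyl-3-(propan-2-yl)-1,2,4,5,8,8a-hexahydroazulene-6-carboxylate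
Product: 15 [(8aR)-8a-methyl-3-(propan-2-yl)-1,2,4,5,8,8a-hexahydroazulen-6-yl]methanol
Conditions: iBu2AlH (3 equiv), CH2Cl2, −78 → 0 °C; aq. potassium sodium tartrate
Reagents that add atoms: none
Why: 1,2-reduction of the α,β-unsaturated tert-butyl ester with excess iBu2AlH should give the primary allylic alcohol.

Step 13
Reactants: 15 [(8aR)-8a-methyl-3-(propan-2-yl)-1,2,4,5,8,8a-hexahydroazulen-6-yl]methanol; 16 vanillic acid (4-hydroxy-3-methoxybenzoic acid)
Product: 17 [(8aR)-8a-methyl-3-(propan-2-yl)-1,2,4,5,8,8a-hexahydroazulen-6-yl]methyl 4-hydroxy-3-methoxybenzoate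
Conditions: PPh3, DIAD, THF, 0 °C → rt
Reagents that add atoms: none
Why: Mitsunobu esterification, in which the carboxylic acid of vanillic acid is far more acidic than its phenol, so the carboxylate should displace the activated primary allylic alcohol (SN2 at CH2, no stereocentre involved) and leave the phenol free.

**Compound list**
1 | ethyl 2-methyl-4-oxocyclohex-2-ene-1-carboxylate (Hagemann's ester, racemic) | CCOC(=O)C1CCC(=O)C=C1C | starting material
2 | tert-butyl diazoacetate | CC(C)(C)OC(=O)C=[N+]=[N-] | starting material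
3 | 5-tert-butyl 1-ethyl 2-methyl-4-oxocyclohept-2-ene-1,5-dicarboxylate | CCOC(=O)C1CCC(C(=O)OC(C)(C)C)C(=O)C=C1C | intermediate
4 | 5-tert-butyl 1-ethyl 4,4-(ethylenedioxy)-2-methylcyclohept-1-ene-1,5-dicarboxylate | CCOC(=O)C1=C(C)CC2(OCCO2)C(C(=O)OC(C)(C)C)CC1 | intermediate
5 | tert-butyl 2,2-(ethylenedioxy)-5-(hydroxymethyl)-4-methylcyclohept-4-ene-1-carboxylate | OCC1=C(C)CC2(OCCO2)C(C(=O)OC(C)(C)C)CC1 | intermediate
6 | tert-butyl 2,2-(ethylenedioxy)-5-formyl-4-methylcyclohept-4-ene-1-carboxylate | O=CC1=C(C)CC2(OCCO2)C(C(=O)OC(C)(C)C)CC1 | intermediate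
7 | isopropylzinc alkoxide of tert-butyl 2,2-(ethylenedioxy)-5-[(1S)-1-hydroxy-2-methylpropyl]-4-methylcyclohept-4-ene-1-carboxylate | CC(C)[Zn]O[C@@H](C(C)C)C1=C(C)CC2(OCCO2)C(C(=O)OC(C)(C)C)CC1 | intermediate
8 | tert-butyl (1R,7S)-3,3-(ethylenedioxy)-7-[(1S)-1-hydroxy-2-methylpropyl]-1-methylbicyclo[5.1.0]octane-4-carboxylate | O1CCOC12C[C@@]3(C)C[C@@]3([C@@H](O)C(C)C)CCC2C(=O)OC(C)(C)C | intermediate
9 | tert-butyl (1R,7S)-3,3-(ethylenedioxy)-1-methyl-7-(2-methylpropanoyl)bicyclo[5.1.0]octane-4-carboxylate | O1CCOC12C[C@@]3(C)C[C@@]3(C(=O)C(C)C)CCC2C(=O)OC(C)(C)C | intermediate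
10 | tert-butyl (1R,7S)-3,3-(ethylenedioxy)-1-methyl-7-(3-methylbut-1-en-2-yl)bicyclo[5.1.0]octane-4-carboxylate | O1CCOC12C[C@@]3(C)C[C@@]3(C(=C)C(C)C)CCC2C(=O)OC(C)(C)C | intermediate
11 | tert-butyl (8aR)-7,7-(ethylenedioxy)-8a-methyl-3-(propan-2-yl)-1,2,4,5,6,7,8,8a-octahydroazulene-6-carboxylate | O1CCOC12C[C@@]3(C)CCC(C(C)C)=C3CCC2C(=O)OC(C)(C)C | intermediate
12 | tert-butyl (8aR)-8a-methyl-7-oxo-3-(propan-2-yl)-1,2,4,5,6,7,8,8a-octahydroazulene-6-carboxylate | O=C1C[C@@]2(C)CCC(C(C)C)=C2CCC1C(=O)OC(C)(C)C | intermediate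
13 | tert-butyl (8aR)-8a-methyl-3-(propan-2-yl)-7-(trifluoromethanesulfonyloxy)-1,2,4,5,8,8a-hexahydroazulene-6-carboxylate | CC(C)(C)OC(=O)C1=C(OS(=O)(=O)C(F)(F)F)C[C@@]2(C)CCC(C(C)C)=C2CC1 | intermediate
14 | tert-butyl (8aR)-8a-methyl-3-(propan-2-yl)-1,2,4,5,8,8a-hexahydroazulene-6-carboxylate | CC(C)(C)OC(=O)C1=CC[C@@]2(C)CCC(C(C)C)=C2CC1 | intermediate
15 | [(8aR)-8a-methyl-3-(propan-2-yl)-1,2,4,5,8,8a-hexahydroazulen-6-yl]methanol | OCC1=CC[C@@]2(C)CCC(C(C)C)=C2CC1 | intermediate
16 | vanillic acid (4-hydroxy-3-methoxybenzoic acid) | COc1cc(C(=O)O)ccc1O | starting material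
17 | [(8aR)-8a-methyl-3-(propan-2-yl)-1,2,4,5,8,8a-hexahydroazulen-6-yl]methyl 4-hydroxy-3-methoxybenzoate | COc1cc(C(=O)OCC2=CC[C@@]3(C)CCC(C(C)C)=C3CC2)ccc1O | target

**Count and risks**
Total step count: 13. Longest linear sequence: 13 steps (1 → 17); 2 and 16 enter as purchased materials.

Step 8. What may go wrong: the catalyst may fail to bind and insert because the alkene and the cyclopropane are crowded by two fully substituted carbons, or insertion may occur at the more substituted cyclopropane bond and stall. The fallback gives up the cyclopropane, sets out from 6 and comes back at 11, using known chemistry only. The alkoxide 7 is quenched instead of cyclopropanated to give the allylic alcohol tert-butyl 2,2-(ethylenedioxy)-5-[(1S)-1-hydroxy-2-methylpropyl]-4-methylcyclohept-4-ene-1-carboxylate F1. Johnson–Claisen rearrangement (CH3C(OEt)3, cat. EtCO2H, xylene, 140 °C) should transfer the carbinol chirality suprafacially to the quaternary carbon and give tert-butyl (4S,5E)-4-(2-ethoxy-2-oxoethyl)-2,2-(ethylenedioxy)-4-methyl-5-(2-methylpropylidene)cycloheptane-1-carboxylate F2. Reduction of the ethyl ester with iBu2AlH gives tert-butyl (4R,5E)-2,2-(ethylenedioxy)-4-(2-hydroxyethyl)-4-methyl-5-(2-methylpropylidene)cycloheptane-1-carboxylate F3. Hydroboration–oxidation of the exocyclic alkene (BH3·THF; NaBO3) gives tert-butyl (4R)-2,2-(ethylenedioxy)-5-(1-hydroxy-2-methylpropyl)-4-(2-hydroxyethyl)-4-methylcycloheptane-1-carboxylate F4. Selective iodination of the primary hydroxyl (I2, PPh3, imidazole) gives tert-butyl (4S)-2,2-(ethylenedioxy)-5-(1-hydroxy-2-methylpropyl)-4-(2-iodoethyl)-4-methylcycloheptane-1-carboxylate F5. Dess–Martin oxidation gives tert-butyl (4S)-2,2-(ethylenedioxy)-4-(2-iodoethyl)-4-methyl-5-(2-methylpropanoyl)cycloheptane-1-carboxylate F6. A Barbier cyclisation with SmI2/HMPA then closes the five-membered ring at the neighbouring bond to give tert-butyl (8aR)-7,7-(ethylenedioxy)-3-hydroxy-8a-methyl-3-(propan-2-yl)decahydroazulene-6-carboxylate F7. Dehydration with Burgess reagent, with equilibration to the tetrasubstituted ring-fusion alkene if needed, should then give 11.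

Step 5. What may go wrong: alkyl transfer to the hindered tetrasubstituted enal may be slow and poorly face-selective, with β-hydride reduction competing, or the directed methylene transfer to the tetrasubstituted alkene may not go to completion. The fallback separates the two events and moves the asymmetric induction to the cyclopropanation; it sets out from 5 and comes back at 9. Allylic alcohol 5 is cyclopropanated with Zn(CH2I)2·DME in the presence of (4R,5R)-2-butyl-N,N,N′,N′-tetramethyl-1,3,2-dioxaborolane-4,5-dicarboxamide to give tert-butyl (1R,7S)-3,3-(ethylenedioxy)-7-(hydroxymethyl)-1-methylbicyclo[5.1.0]octane-4-carboxylate F8. Dess–Martin oxidation gives tert-butyl (1R,7S)-3,3-(ethylenedioxy)-7-formyl-1-methylbicyclo[5.1.0]octane-4-carboxylate F9. Addition of iPrMgCl/CeCl3 gives 8 together with its carbinol epimer tert-butyl (1R,7S)-3,3-(ethylenedioxy)-7-[(1R)-1-hydroxy-2-methylpropyl]-1-methylbicyclo[5.1.0]octane-4-carboxylate F10. Both are oxidised as in step 6 to 9.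

Step 7. What may go wrong: the doubly α-branched ketone may not react with the titanium methylene reagent, or the Lewis-acidic medium may erode the ketal. The fallback replaces direct methylenation by addition–elimination (Peterson olefination); it sets out from 9 and comes back at 10. Me3SiCH2Li/CeCl3 adds to the ketone to give tert-butyl (1R,7S)-3,3-(ethylenedioxy)-7-[2-hydroxy-3-methyl-1-(trimethylsilyl)butan-2-yl]-1-methylbicyclo[5.1.0]octane-4-carboxylate F11, and syn-elimination of the potassium alkoxide (KN(SiMe3)2, THF, 0 °C) should give 10.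

Further compounds
F1 | step 8 | tert-butyl 2,2-(ethylenedioxy)-5-[(1S)-1-hydroxy-2-methylpropyl]-4-methylcyclohept-4-ene-1-carboxylate | O[C@@H](C(C)C)C1=C(C)CC2(OCCO2)C(C(=O)OC(C)(C)C)CC1
F2 | step 8 | tert-butyl (4S,5E)-4-(2-ethoxy-2-oxoethyl)-2,2-(ethylenedioxy)-4-methyl-5-(2-methylpropylidene)cycloheptane-1-carboxylate | CCOC(=O)C[C@]1(C)CC2(OCCO2)C(C(=O)OC(C)(C)C)CC/C1=C\C(C)C
F3 | step 8 | tert-butyl (4R,5E)-2,2-(ethylenedioxy)-4-(2-hydroxyethyl)-4-methyl-5-(2-methylpropylidene)cycloheptane-1-carboxylate | OCC[C@]1(C)CC2(OCCO2)C(C(=O)OC(C)(C)C)CC/C1=C\C(C)C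
F4 | step 8 | tert-butyl (4R)-2,2-(ethylenedioxy)-5-(1-hydroxy-2-methylpropyl)-4-(2-hydroxyethyl)-4-methylcycloheptane-1-carboxylate | OCC[C@]1(C)CC2(OCCO2)C(C(=O)OC(C)(C)C)CCC1C(O)C(C)C
F5 | step 8 | tert-butyl (4S)-2,2-(ethylenedioxy)-5-(1-hydroxy-2-methylpropyl)-4-(2-iodoethyl)-4-methylcycloheptane-1-carboxylate | ICC[C@]1(C)CC2(OCCO2)C(C(=O)OC(C)(C)C)CCC1C(O)C(C)C
F6 | step 8 | tert-butyl (4S)-2,2-(ethylenedioxy)-4-(2-iodoethyl)-4-methyl-5-(2-methylpropanoyl)cycloheptane-1-carboxylate | ICC[C@]1(C)CC2(OCCO2)C(C(=O)OC(C)(C)C)CCC1C(=O)C(C)C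
F7 | step 8 | tert-butyl (8aR)-7,7-(ethylenedioxy)-3-hydroxy-8a-methyl-3-(propan-2-yl)decahydroazulene-6-carboxylate | O1CCOC12C[C@@]3(C)CCC(O)(C(C)C)C3CCC2C(=O)OC(C)(C)C
F8 | step 5 | tert-butyl (1R,7S)-3,3-(ethylenedioxy)-7-(hydroxymethyl)-1-methylbicyclo[5.1.0]octane-4-carboxylate | O1CCOC12C[C@@]3(C)C[C@@]3(CO)CCC2C(=O)OC(C)(C)C
F9 | step 5 | tert-butyl (1R,7S)-3,3-(ethylenedioxy)-7-formyl-1-methylbicyclo[5.1.0]octane-4-carboxylate | O1CCOC12C[C@@]3(C)C[C@@]3(C=O)CCC2C(=O)OC(C)(C)C
F10 | step 5 | tert-butyl (1R,7S)-3,3-(ethylenedioxy)-7-[(1R)-1-hydroxy-2-methylpropyl]-1-methylbicyclo[5.1.0]octane-4-carboxylate | O1CCOC12C[C@@]3(C)C[C@@]3([C@H](O)C(C)C)CCC2C(=O)OC(C)(C)C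
F11 | step 7 | tert-butyl (1R,7S)-3,3-(ethylenedioxy)-7-[2-hydroxy-3-methyl-1-(trimethylsilyl)butan-2-yl]-1-methylbicyclo[5.1.0]octane-4-carboxylate | O1CCOC12C[C@@]3(C)C[C@@]3(C(O)(C[Si](C)(C)C)C(C)C)CCC2C(=O)OC(C)(C)C
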